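Pick one flask.

in all of them: E 10 mol%
- west: J 0.54 M; temperature −10 °C; run made earlier
- north: J 1.2 M; temperature 10 °C; run made earlier
- red: J 0.80 M; at −5 °C throughout; time 80 min
- grey: J 0.80 M; at 25 °C until 15 min, from then on at −5 °C; time 80 min

| run | time / min | X / % | J / % |
|---|---|---|---|
| west | 50.0 | 1 | 97 |
| west | 80.0 | 3 | 96 |
| west | 150 | 1 | 90 |
| west | 180 | 3 | 88 |
| west | 240 | 3 | 84 |
| west | 300 | 5 | 84 |
| north | 6.00 | 2 | 91 |
| north | 20.0 | 11 | 77 |
| north | 30.0 | 18 | 68 |
| north | 50.0 | 21 | 54 |
| north | 80.0 | 36 | 36 |
| north | 120 | 49 | 23 |

(scatter of a reading: 2 percentage points)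

* the flask that ends with the higher amount of X, in percent of the J charged, or "neither" when 2 percentage points or less lies between them (red / grey / neither)
* final X, as a percentage of the J charged, in red
* final X, as a percentage of the J charged, in grey

I take the rate of loss of J as proportional to J, with the same rate per J at both concentrations. The last readings then give a rate constant of 0.0122 min⁻¹ in the north run and 5.81 × 10⁻⁴ min⁻¹ in the west run, and their two temperatures give an activation energy of 94.4 kJ mol⁻¹. So J goes with 0.0921 min⁻¹ at 25 °C and 0.00130 min⁻¹ at −5 °C.

Rate constant times minutes, summed over a flask's history, comes to 0.104 for red and 1.47 for grey. I call this sum the J clock, and J left is e to the minus clock. By this estimate 90.1% of J stands in red at the end and 23.1% in grey, so I reckon on a loss of 76.9% of the J in grey and 9.87% in red.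

Lost J is not all X, though. The selectivity, X per J lost, reads 0.312 at the end of the west run and 0.636 at the end of the north run, both with the scatter of their readings. Taking these as brackets, I expect red between 3.09% and 6.28% and grey between 24.0% and 48.9%. The low end for grey stands above the high end for red, so I charge grey.

The forecast also says grey, with red at 3% (1% to 6%) and grey at 50% (33% to 65%), and notes: “This suggests a slow intermediate or a temperature-dependent side path.” Its grey figure is what the last north reading of X gives when taken over. My bracket for grey reaches lower than its low end.

The simulation gives grey, with red at 2.54% and grey at 33.0%, which is 17 percentage points below the forecast.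

    E + Q → E + X (k = 2.15 M⁻¹ min⁻¹, Ea = 68.0 kJ mol⁻¹)
    Q → L (k = 0.216 min⁻¹, Ea = 89.0 kJ mol⁻¹)
    J → Q (k = 0.0919 min⁻¹, Ea = 93.0 kJ mol⁻¹)
    (constants at 25 °C)

Red ends with 89.5% of J and grey with 23.0%, where the clocks gave 90.1% and 23.1%. At the end, grey's X per J lost is 0.428. The neighbouring flask is red's charge run at 20 °C for the same time. Its clock is 3.85, which leaves 2.13% of J. That flask ends with 2.07% of J and 46.7% of X.

The readings were generated by integration with constants of no real substance; scatter was added.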